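The numbers were chosen freely, and the outcome is calculated.

Start from the target, which stands at the end of a chain fed by intermediate A and free coupling partner.

    substrate → intermediate A (k1 = 0.0049 min⁻¹)
    substrate ⇌ intermediate B (K2 = 0.67, k2 = 6.4 × 10⁻⁴ min⁻¹)
    coupling partner + intermediate A ⇌ intermediate C (K3 = 0.94 M⁻¹, k3 = 0.16 M⁻¹ min⁻¹)
    intermediate C ⇌ target (K4 = 0.81, k4 = 0.018 min⁻¹)
    substrate + intermediate C → side product (k5 = 0.30 M⁻¹ min⁻¹)
    coupling partner ⇌ dormant form (K6 = 1.2, k6 = 0.060 min⁻¹)

the same everywhere: coupling partner 0.210 M; time 15 h
- Friday's: substrate 0.20 M
- Sunday's: substrate 0.40 M
- Thursday's: substrate 0.80 M

- in percentages every species weighs as the substrate in it: one side product counts as two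
- "hardly changes" means that all values lie within two and a half points (for a concentration: within two and a half percent of the largest)
- run time (Friday's): 15 h

1. [target] at the end for Friday's, Sunday's, Thursday's, in this order
2. the course of these numbers from the first flask to the last (hardly changes / falls all the way / rises all the way / falls, then rises / rises, then falls)

First ask what an error in each constant costs. Set aside the rate constant between intermediate C and target: that pair relaxes with a half-life of 0.287 h, far shorter than the 15 h run, so its equilibrium constant 0.81 counts instead. Treat coupling partner and dormant form the same way, since they relax in 0.105 h, which leaves 1.2. Treat the binding step likewise, since intermediate C falls apart with a half-life of 4.07 min, which leaves 0.94 M⁻¹. Leave out intermediate B, because substrate reaches it with a forward half-life of 18 h, slower than the 2.4 h towards intermediate A. Know 0.81 well: the target stands to intermediate C in that ratio, so at a given intermediate C an error in it passes in full into the target. Know the binding constant well too, though its error does not simply pass through: a larger value makes more intermediate C, which also feeds the side product, and that spends coupling partner. Know 0.30 M⁻¹ min⁻¹ and 0.0049 min⁻¹ well too, but as a ratio, because it sets how much side product forms.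

Now multiply the two equilibrium constants into the target quotient 0.761 M⁻¹, the target standing per unit of intermediate A times free coupling partner, a pre-equilibrium. Let x be the side product concentration. Each side product spends two substrates and one partner, so intermediate A is about the substrate charge minus 2 times x, and free partner about the partner charge minus x, divided by 1 plus 1.2; intermediates C and target are neglected in these balances.

Guess x as the substrate charge over 5. The quotient then gives 0.00706 M, 0.0108 M and 0.00831 M for Friday's, Sunday's and Thursday's.

Put that back. Intermediate C is the target over 0.81, and r, the side-product rate over the rate towards intermediate A, is 0.30 M⁻¹ min⁻¹ times intermediate C over 0.0049 min⁻¹. Since r starts at zero, take 0.5 of it as its mean, and x becomes the charge times r/(1+r): 0.0421 M, 0.116 M, 0.191 M. The second round gives 0.00673 M, 0.00547 M, 0.00273 M. The rounds swing, so commit to their means: 0.00689 M, 0.00814 M, 0.00552 M. My row is higher on Sunday's than on either neighbour.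

The forecast gives 0.0058 M, 0.0056 M, 0.0017 M, a course that falls all the way, on the ground that “each side-product event permanently removes a bound partner”. It parts from my row in shape.

The simulation gives 0.00577 M, 0.00666 M, 0.00356 M: rises, then falls. The row reads as turning near a substrate charge of 0.37 M. Use the quotient on Friday's flask at 15.0 h: 0.761 M⁻¹ times intermediate A at 0.104 M and coupling partner at 0.0733 M gives 0.00579 M. Use it on Thursday's flask at 15.0 h: intermediate A at 0.396 M and coupling partner at 0.0118 M give 0.00357 M, with 5.64% of the partner's own charge left free.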